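Per second and per litre, the test is whether gas crosses into solution faster than the catalyst consumes it.

    gas phase ⇌ dissolved gas, rate k1*(csat - [dissolved gas]) (k1 = 30.3 s⁻¹, csat = 9.9 mM)
    catalyst + added ligand ⇌ idle complex, settled at all times (K2 = 13 L mol⁻¹)
    dissolved gas + target → over-reaction product (k3 = 1.87 L mol⁻¹ s⁻¹)
    starting material + dissolved gas + catalyst → catalyst + target (k4 = 63.4 L² mol⁻² s⁻¹)

starting material 0.30 M; gas phase 9.9 mM (held); catalyst 45 mM; added ligand 250 mM; time 20 s

- at the start none of the gas is dissolved
- run time (flask): 20 s

- summer: doubling the amount of catalyst, all else as stated
- dawn: doubling the transfer coefficient of step 1, all else as stated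
- midnight: doubling the saturation concentration of gas phase, all else as stated

- the target standing at 20 s, as a percentage of the starting material charged
- the change that raises the amount of target at 20 s, in percent of the starting material charged most ("none" if none brings more than 2 percentage points) (summer / dawn / midnight / none)
- amount of target at 20 s, in percent of the starting material charged, after dawn

At balance with the added ligand, the charge leaves 11.8 mM of free catalyst. With starting material taken as charged, dissolved gas is consumed in a pseudo-first-order way, with coefficient 0.224 s⁻¹. Transfer has coefficient 30.3 s⁻¹, so transfer far outruns use. Dividing one by the other removes time and gives 135. This is the supply number, transfer coefficient over gas-use coefficient. Dissolved gas then balances at a share of saturation equal to the number over one plus the number, here 99.3%.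

Turn the question round. For dawn to pay, this number must stand at about one or below; at one, dissolved gas sits at half of saturation, and below one at less. This flask stands far above that, and dawn moves the share merely to 99.6%.

With the gas level steady, the flask runs as two consecutive first-order steps, with coefficients 0.00734 s⁻¹ and 0.0184 s⁻¹. That reckons target at 11.4%. Summer lifts free catalyst to 26.3 mM, more than twice the present amount. Midnight doubles both coefficients, so summer is the pick reckoned here.

The forecast gives 11.4%, summer and 11.4% after dawn, holding that “gas transfer is so fast that the dissolved gas sits near saturation”.

The simulation gives 11.4%, summer with 12 percentage points against 6.3 points for midnight, and 11.4% after dawn.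

In this flask, dissolved gas stands at 99.3% of saturation at 2.00 s. Scaling 11.4% by the share's rise puts dawn's gain at 0.042 points, and the run gives 0.041 points. Tying up catalyst as idle complex is the largest single effect: without it this flask gives 34.9% of target, not 11.4%.

In the neighbour flask with 0.10 M of added ligand, free catalyst is 22.4 mM, the supply number 71.0, and dissolved gas 0.00976 M. The simulation gives 0.00976 M of dissolved gas and 20.1% of target there.

(The numbers come from no measurement.)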